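**Plan**

- Retrosynthesis: remove the O-benzyl group from the phenol, then cut the C3–CH2Ar bond (enolate benzylation). Then cut the O1–C5 and C3–C4 bonds of the dihydrofuran-2(3H)-one ring in one operation, which leads to a (Z)-alkenyl p-tolyl sulfoxide (C5=C4, arylmethyl on C4) and dichloroketene (C3, C2 and its oxygen).
- Enabling feature: C5 of the lactone ring is an unsubstituted O–CH2 carbon next to the non-epimerisable stereocentre C4. C5 can therefore carry sulfur for one step, the sulfinyl oxygen ends up in the carboxyl group, and C3 can carry two chlorine atoms until the second benzyl group is introduced.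
- Forward: the side chain is built first (steps 1–5), the only new ring (the lactone) arises in step 6, the Cl and S helpers leave in step 7, the trimethoxybenzyl unit is joined in step 8 and the phenol is freed in step 9.
- Stereochemistry: C4 comes from the sulfur stereocentre of commercial menthyl (S)-p-toluenesulfinate by sulfur-to-carbon chirality transfer in a [3,3] shift. C3 is set by alkylation anti to the C4 substituent (trans).

Key step: step 6

Assumption: the sense of chirality transfer in step 6 follows the chair transition state with the p-tolyl group pseudo-equatorial and the sulfur lone pair syn to the alkene; on this model the (R)-sulfur/(Z)-alkene pairing should give the (R) arrangement at C4.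

**Route**

Step 1
Reactants: 1 4-(benzyloxy)-3,5-dimethoxybenzaldehyde
Product: 2 [4-(benzyloxy)-3,5-dimethoxyphenyl]methanol
Conditions: NaBH4, MeOH, 0 °C to rt
Reagents that add atoms: none
Why: Borohydride reduction of an aromatic aldehyde to the benzylic alcohol is fast and touches neither the benzyl ether nor the methyl ethers; no stereocentre is formed.

Step 2
Reactants: 2 [4-(benzyloxy)-3,5-dimethoxyphenyl]methanol
Product: 3 2-(benzyloxy)-5-(bromomethyl)-1,3-dimethoxybenzene
Conditions: PBr3, CH2Cl2, 0 °C
Reagents that add atoms: phosphorus tribromide, BrP(Br)Br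
Why: Conversion of a benzylic alcohol into the bromide with PBr3 (SN2 displacement on the intermediate phosphite ester) is routine for alkoxy-substituted benzyl alcohols and creates no stereocentre.

Step 3
Reactants: 3 2-(benzyloxy)-5-(bromomethyl)-1,3-dimethoxybenzene; 4 ethynylmagnesium bromide (excess)
Product: 5 2-(benzyloxy)-1,3-dimethoxy-5-(prop-2-yn-1-yl)benzene
Conditions: CuBr (10 mol %), THF, 0 °C to reflux
Reagents that add atoms: none
Why: Copper-catalysed cross-coupling of a benzylic bromide with an alkynyl Grignard reagent joins the sp3 and sp carbons, and the excess of 4 should keep the product from being benzylated a second time; no stereocentre is formed.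

Step 4
Reactants: 5 2-(benzyloxy)-1,3-dimethoxy-5-(prop-2-yn-1-yl)benzene; 6 (1R,2S,5R)-2-isopropyl-5-methylcyclohexyl (S)-4-methylbenzenesulfinate
Product: 8 (S)-2-(benzyloxy)-1,3-dimethoxy-5-{3-[(4-methylphenyl)sulfinyl]prop-2-yn-1-yl}benzene, via alkynylmagnesium bromide 7 (not isolated)
Conditions: EtMgBr, THF, 0 °C to rt; then added to 6 in toluene, −20 °C; aqueous quench
Reagents that add atoms: none
Why: Andersen sulfoxide synthesis, in which the alkynyl Grignard reagent 7 displaces menthoxide at sulfur with inversion, so the sulfur stereocentre of 8 comes directly from the commercial (S)-sulfinate (the descriptor stays (S) only because the alkynyl group outranks p-tolyl).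

Step 5
Reactants: 8 (S)-2-(benzyloxy)-1,3-dimethoxy-5-{3-[(4-methylphenyl)sulfinyl]prop-2-yn-1-yl}benzene
Product: 9 2-(benzyloxy)-1,3-dimethoxy-5-{(Z)-3-[(R)-(4-methylphenyl)sulfinyl]prop-2-en-1-yl}benzene
Conditions: H2 (1 atm), RhCl(PPh3)3 (5 mol %), benzene, rt
Reagents that add atoms: none
Why: Homogeneous syn-semihydrogenation of the alkynyl sulfoxide with RhCl(PPh3)3 should stop at the (Z)-alkene, leaves the benzyl ether and the sulfur configuration untouched (the descriptor changes to (R) only through the priority rules) and sets the alkene geometry that the key step reads.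

Step 6
Reactants: 9 2-(benzyloxy)-1,3-dimethoxy-5-{(Z)-3-[(R)-(4-methylphenyl)sulfinyl]prop-2-en-1-yl}benzene
Product: 12 (4S,5R)-4-[4-(benzyloxy)-3,5-dimethoxybenzyl]-3,3-dichloro-5-[(4-methylphenyl)sulfanyl]dihydrofuran-2(3H)-one, via acyloxysulfonium enolate 10 (not isolated), via thionium carboxylate 11 (not isolated)
Conditions: Cl3CCOCl, Zn(Cu), THF, −45 °C to 0 °C (dichloroketene formed in the flask)
Reagents that add atoms: trichloroacetyl chloride, ClC(Cl)(Cl)C(Cl)=O
Why: The nucleophilic sulfinyl oxygen of 9 adds to the carbonyl carbon of dichloroketene to give the acyloxysulfonium enolate 10, which undergoes a [3,3]-sigmatropic shift (S–O bond broken, bond made between the dichloro carbon and the alkene carbon that carries the arylmethyl group) to the thionium carboxylate 11, whose carboxylate then adds to the thionium carbon. The closest known reaction type is the Marino lactonization of enantiopure alkenyl sulfoxides with dichloroketene, a Claisen-type rearrangement ended by an additive Pummerer capture. The lactone is the only ring closed, and it closes in the 5-exo-trig mode by attack of a carboxylate oxygen on the C=S+ carbon; the C–C bond is made before that through a six-membered chair transition state and closes no ring by itself. The new stereocentre C4 is controlled by the sulfur stereocentre together with the (Z) geometry: with p-tolyl pseudo-equatorial and the lone pair syn to the alkene (enforced by allylic strain with the cis arylmethyl group), the enolate carbon is tethered to the face that carries the S–O bond, which should give the arrangement that becomes (R) at C4 of the target, while C5 should form cis to the arylmethyl group because both new bonds arrive on the same face and is erased in step 7. The step needs O-acylation of the sulfoxide in preference to (2+2) cycloaddition at the alkene or acylation of the electron-rich arene, which the high nucleophilicity of the sulfinyl oxygen at low temperature should secure, and it needs geometrically pure 9, since alkene geometry and sulfur configuration together fix the face.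

Step 7
Reactants: 12 (4S,5R)-4-[4-(benzyloxy)-3,5-dimethoxybenzyl]-3,3-dichloro-5-[(4-methylphenyl)sulfanyl]dihydrofuran-2(3H)-one
Product: 13 (R)-4-[4-(benzyloxy)-3,5-dimethoxybenzyl]dihydrofuran-2(3H)-one
Conditions: Bu3SnH (4 equiv), AIBN (cat.), toluene, 110 °C
Reagents that add atoms: none
Why: Radical-chain reduction with Bu3SnH should remove both α-chlorine atoms (via the stabilised α-carbonyl radical) and the arylsulfanyl group (via the oxygen-stabilised radical at C5) without touching the C4 stereocentre, the lactone or the benzyl ether, and so takes out the helper atoms of the key step.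

Step 8
Reactants: 13 (R)-4-[4-(benzyloxy)-3,5-dimethoxybenzyl]dihydrofuran-2(3H)-one; 14 5-(bromomethyl)-1,2,3-trimethoxybenzene
Product: 16 (3R,4R)-4-[4-(benzyloxy)-3,5-dimethoxybenzyl]-3-(3,4,5-trimethoxybenzyl)dihydrofuran-2(3H)-one, via lithium enolate 15 (not isolated)
Conditions: LiN(SiMe3)2, THF, −78 °C; then 14, DMPU, −78 to −40 °C
Reagents that add atoms: none
Why: Trans-selective alkylation of a β-substituted γ-butyrolactone enolate, in which the benzylic bromide approaches the planar enolate 15 anti to the C4 arylmethyl group and so should set C3 as (R), the thermodynamically favoured trans arrangement.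

Step 9
Reactants: 16 (3R,4R)-4-[4-(benzyloxy)-3,5-dimethoxybenzyl]-3-(3,4,5-trimethoxybenzyl)dihydrofuran-2(3H)-one
Product: 17 (3R,4R)-4-(4-hydroxy-3,5-dimethoxybenzyl)-3-(3,4,5-trimethoxybenzyl)dihydrofuran-2(3H)-one
Conditions: H2 (1 atm), 10% Pd/C, EtOAc–EtOH, rt
Reagents that add atoms: none
Why: Hydrogenolysis of the benzyl aryl ether over Pd on carbon should free the phenol under neutral conditions that leave the lactone, the methyl ethers and both stereocentres untouched.

**Compound list**

1 | 4-(benzyloxy)-3,5-dimethoxybenzaldehyde | COc1cc(C=O)cc(OC)c1OCc1ccccc1 | starting material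
2 | [4-(benzyloxy)-3,5-dimethoxyphenyl]methanol | COc1cc(CO)cc(OC)c1OCc1ccccc1 | intermediate
3 | 2-(benzyloxy)-5-(bromomethyl)-1,3-dimethoxybenzene | COc1cc(CBr)cc(OC)c1OCc1ccccc1 | intermediate
4 | ethynylmagnesium bromide | C#C[Mg]Br | starting material
5 | 2-(benzyloxy)-1,3-dimethoxy-5-(prop-2-yn-1-yl)benzene | COc1cc(CC#C)cc(OC)c1OCc1ccccc1 | intermediate
6 | (1R,2S,5R)-2-isopropyl-5-methylcyclohexyl (S)-4-methylbenzenesulfinate | C[C@@H]1CC[C@H]([C@@H](C1)O[S@](=O)c1ccc(C)cc1)C(C)C | starting material
7 | {3-[4-(benzyloxy)-3,5-dimethoxyphenyl]prop-1-yn-1-yl}magnesium bromide | COc1cc(CC#C[Mg]Br)cc(OC)c1OCc1ccccc1 | intermediate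
8 | (S)-2-(benzyloxy)-1,3-dimethoxy-5-{3-[(4-methylphenyl)sulfinyl]prop-2-yn-1-yl}benzene | Cc1ccc(cc1)[S@](=O)C#CCc1cc(OC)c(OCc2ccccc2)c(OC)c1 | intermediate
9 | 2-(benzyloxy)-1,3-dimethoxy-5-{(Z)-3-[(R)-(4-methylphenyl)sulfinyl]prop-2-en-1-yl}benzene | Cc1ccc(cc1)[S@](=O)/C=C\Cc1cc(OC)c(OCc2ccccc2)c(OC)c1 | intermediate
10 | acyloxysulfonium enolate zwitterion (sulfinyl oxygen of 9 bonded to the dichloroketene carbonyl carbon) | Cc1ccc(cc1)[S@+](OC([O-])=C(Cl)Cl)/C=C\Cc1cc(OC)c(OCc2ccccc2)c(OC)c1 | intermediate
11 | thionium carboxylate (2,2-dichloro-3-(arylmethyl)-4-(p-tolylsulfonio)but-3-enoate, new stereocentre at C3 of the chain) | [O-]C(=O)C(Cl)(Cl)[C@@H](Cc1cc(OC)c(OCc2ccccc2)c(OC)c1)C=[S+]c1ccc(C)cc1 | intermediate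
12 | (4S,5R)-4-[4-(benzyloxy)-3,5-dimethoxybenzyl]-3,3-dichloro-5-[(4-methylphenyl)sulfanyl]dihydrofuran-2(3H)-one (4,5-cis) | O=C1O[C@H](Sc2ccc(C)cc2)[C@H](Cc2cc(OC)c(OCc3ccccc3)c(OC)c2)C1(Cl)Cl | intermediate
13 | (R)-4-[4-(benzyloxy)-3,5-dimethoxybenzyl]dihydrofuran-2(3H)-one | O=C1OC[C@H](Cc2cc(OC)c(OCc3ccccc3)c(OC)c2)C1 | intermediate
14 | 5-(bromomethyl)-1,2,3-trimethoxybenzene | COc1cc(CBr)cc(OC)c1OC | starting material
15 | lithium enolate of 13 | [Li]OC1=C[C@@H](Cc2cc(OC)c(OCc3ccccc3)c(OC)c2)CO1 | intermediate
16 | (3R,4R)-4-[4-(benzyloxy)-3,5-dimethoxybenzyl]-3-(3,4,5-trimethoxybenzyl)dihydrofuran-2(3H)-one | COc1cc(C[C@H]2COC(=O)[C@@H]2Cc2cc(OC)c(OC)c(OC)c2)cc(OC)c1OCc1ccccc1 | intermediate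
17 | (3R,4R)-4-(4-hydroxy-3,5-dimethoxybenzyl)-3-(3,4,5-trimethoxybenzyl)dihydrofuran-2(3H)-one | COc1cc(C[C@H]2COC(=O)[C@@H]2Cc2cc(OC)c(OC)c(OC)c2)cc(OC)c1O | target

**Step count and risks**

Total step count: 9. Longest linear sequence: 9 steps (1 to 17).

Steps most likely to fail:

1. Step 6. Sulfur-to-carbon chirality transfer may be incomplete if a transition state with the p-tolyl group inside competes, and the ketene may be consumed by oligomerisation before O-acylation. The fallback leaves the sulfoxide strategy; it sets out from 1 and comes back at 13. Stobbe condensation of 1 with dimethyl succinate (NaOMe, MeOH, reflux) should give (E)-4-[4-(benzyloxy)-3,5-dimethoxyphenyl]-3-(methoxycarbonyl)but-3-enoic acid F1. Asymmetric hydrogenation of F1 as its triethylammonium salt with [Rh(cod)2]BF4 and a C2-symmetric bisphospholane ligand (the ligand antipode that delivers the (R) acid to be fixed in a pilot run) should give (R)-4-[4-(benzyloxy)-3,5-dimethoxyphenyl]-3-(methoxycarbonyl)butanoic acid F2. Reduction of the ester group of the potassium salt of F2 with Ca(BH4)2 (from CaCl2 and NaBH4, EtOH) followed by acidification should close the lactone to 13.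

2. Step 4. Base-mediated propargyl-to-allenyl isomerisation of the activated CH2 group under the Grignard conditions, or attack of a second equivalent of the Grignard reagent at sulfur, may erode the product. The fallback avoids the alkynyl sulfoxide altogether; it sets out from 5 and comes back at 9, so that step 5 is also replaced. Iodination of 5 (N-iodosuccinimide, AgNO3 cat., acetone) should give 2-(benzyloxy)-5-(3-iodoprop-2-yn-1-yl)-1,3-dimethoxybenzene F3. Diimide reduction (2-nitrobenzenesulfonylhydrazide, Et3N, THF–i-PrOH) should give the (Z)-iodoalkene 2-(benzyloxy)-5-[(Z)-3-iodoprop-2-en-1-yl]-1,3-dimethoxybenzene F4. Iodine–lithium exchange (t-BuLi, Et2O, −78 °C) should give the (Z)-alkenyllithium F5, which on addition to 6 at −78 °C should give 9 with inversion at sulfur and retention of the alkene geometry.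

3. Step 7. Homolysis of the C–S bond may be too slow, so that the reduction stalls after dechlorination. The fallback replaces the single radical reduction by two polar ones; it sets out from 12 and comes back at 13. Zinc dust in AcOH should remove both chlorine atoms to give (4R,5R)-4-[4-(benzyloxy)-3,5-dimethoxybenzyl]-5-[(4-methylphenyl)sulfanyl]dihydrofuran-2(3H)-one F6. Desulfurisation of F6 with nickel boride (NiCl2·6H2O, NaBH4, MeOH–THF, 0 °C), which spares benzyl ethers, should give 13.

**Further compounds**

F1 | step 6 | (E)-4-[4-(benzyloxy)-3,5-dimethoxyphenyl]-3-(methoxycarbonyl)but-3-enoic acid | OC(=O)C/C(C(=O)OC)=C\c1cc(OC)c(OCc2ccccc2)c(OC)c1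
F2 | step 6 | (R)-4-[4-(benzyloxy)-3,5-dimethoxyphenyl]-3-(methoxycarbonyl)butanoic acid | OC(=O)C[C@@H](Cc1cc(OC)c(OCc2ccccc2)c(OC)c1)C(=O)OC
F3 | step 4 | 2-(benzyloxy)-5-(3-iodoprop-2-yn-1-yl)-1,3-dimethoxybenzene | IC#CCc1cc(OC)c(OCc2ccccc2)c(OC)c1
F4 | step 4 | 2-(benzyloxy)-5-[(Z)-3-iodoprop-2-en-1-yl]-1,3-dimethoxybenzene | I/C=C\Cc1cc(OC)c(OCc2ccccc2)c(OC)c1
F5 | step 4 | {(Z)-3-[4-(benzyloxy)-3,5-dimethoxyphenyl]prop-1-en-1-yl}lithium | [Li]/C=C\Cc1cc(OC)c(OCc2ccccc2)c(OC)c1
F6 | step 7 | (4R,5R)-4-[4-(benzyloxy)-3,5-dimethoxybenzyl]-5-[(4-methylphenyl)sulfanyl]dihydrofuran-2(3H)-one | O=C1O[C@H](Sc2ccc(C)cc2)[C@H](Cc2cc(OC)c(OCc3ccccc3)c(OC)c2)C1
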